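**Plan**

1. The retrosynthesis cuts one bond only: the biaryl bond from C6 of ring A of the acacetin half to C8'' of ring A of the 7,4'-di-O-methylapigenin half. Beyond it, only two O-helpers are removed (7-O-benzyl and 5''-O-methyl).
2. In the forward direction no ring is built. Acacetin 1 is benzylated at O7 to give 2. Then 2 and 5,7,4'-trimethoxyflavone 3 are joined C–H to C–H in one flask by an oxidative cross-coupling through an aryl-λ3-iodane, the laboratory counterpart of the dehydrogenative pairing of apigenin-type monomers in biosynthesis. One BCl3 step then removes both helpers.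
3. Enabling feature: each ring A is a phloroglucinol-type arene whose most nucleophilic CH is switched by the group on O5. With 5-OMe it is C8 (between O1 and 7-OMe); with a free 5-OH hydrogen-bonded to the C4 carbonyl it is C6 (between 5-OH and 7-OR). These are the two atoms of the bond to be made.
4. Stereochemistry: the target has no stereocentre. The axis with four ortho substituents forms without control, as the racemate.

Key step: step 2

Remark: the target is drawn without an axial descriptor, so the racemic axis is taken as the goal.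

**Route**

Step 1
Reactants: 1 acacetin (5,7-dihydroxy-2-(4-methoxyphenyl)-4H-chromen-4-one)
Product: 2 7-(benzyloxy)-5-hydroxy-2-(4-methoxyphenyl)-4H-chromen-4-one
Conditions: BnBr (1.1 equiv), K2CO3 (1.5 equiv), acetone, reflux
Reagents that add atoms: benzyl bromide, BrCc1ccccc1
Why: Williamson etherification; the 7-OH is the only acidic, unchelated phenol (the 5-OH is tied to the C4 carbonyl by a hydrogen bond), so mono-O-benzylation at O7 is expected.

Step 2
Reactants: 3 5,7-dimethoxy-2-(4-methoxyphenyl)-4H-chromen-4-one (apigenin trimethyl ether); 2 7-(benzyloxy)-5-hydroxy-2-(4-methoxyphenyl)-4H-chromen-4-one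
Product: 5 7-(benzyloxy)-6-[5,7-dimethoxy-2-(4-methoxyphenyl)-4-oxo-4H-chromen-8-yl]-5-hydroxy-2-(4-methoxyphenyl)-4H-chromen-4-one (racemic axis), via flavon-8-yl(phenyl)iodonium tosylate 4 (not isolated)
Conditions: PhI(OH)OTs (1.0 equiv), (CF3)2CHOH (HFIP), rt; then 2 (1.5 equiv), BF3·OEt2 (20 mol %), HFIP–CH2Cl2, rt to 40 °C
Reagents that add atoms: none
Why: Proposed new method: PhI(OH)OTs should attack 3 by SEAr at C8 of ring A to give the aryl(phenyl)-λ3-iodane 4, and in HFIP the BF3-activated salt should form a charge-transfer complex with 2, pass one electron from 2 to the iodane within the complex, couple C6 of the resulting radical cation with the ipso carbon C8 as PhI departs, and lose a proton to restore both arenes. The closest known reaction type is the metal-free oxidative cross-coupling of two electron-rich arenes through an aryl(phenyl)iodonium salt made in situ in a fluoroalcohol, which has not been shown for flavone rings or for a biaryl axis with four ortho substituents. No ring is closed and no stereocentre is set; the C6–C8'' axis forms as the racemate. Cross-selectivity needs no electronic bias, because all oxidant is bound in 4 before 2 is added, so neither homodimer has a path, and O-arylation is shut off because the 7-OH of 2 is benzylated and its 5-OH is chelated. The site on 3 is fixed by the 5-O-methyl group: C6 lies between two OMe groups, and C8, between O1 and 7-OMe, is where 5,7-dialkoxyflavones take up electrophiles. The site on 2 is fixed by the free 5-OH, whose hydrogen bond to the C4 carbonyl makes C6 (between 5-OH and 7-OBn) and not C8 the nucleophilic carbon, as in the 6-iodination of 5-hydroxy-7-alkoxyflavones.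

Step 3
Reactants: 5 7-(benzyloxy)-6-[5,7-dimethoxy-2-(4-methoxyphenyl)-4-oxo-4H-chromen-8-yl]-5-hydroxy-2-(4-methoxyphenyl)-4H-chromen-4-one
Product: 6 5,7-dihydroxy-6-[5-hydroxy-7-methoxy-2-(4-methoxyphenyl)-4-oxo-4H-chromen-8-yl]-2-(4-methoxyphenyl)-4H-chromen-4-one (agathisflavone 4',7'',4'''-trimethyl ether, racemic axis)
Conditions: BCl3 (6 equiv), C6HMe5 (3 equiv), CH2Cl2, −78 to 0 °C; then H2O
Reagents that add atoms: none
Why: Lewis-acid ether cleavage, in which BCl3 ionises the benzyl ether (the benzyl cation is trapped by pentamethylbenzene) and cleaves the 5''-O-methyl group through its six-membered chelate with the C4'' carbonyl, the known selective peri-demethylation of polymethoxyflavones, while the unchelated 7''-, 4'- and 4'''-OMe groups should stay.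

**Compound list**

1 | acacetin, 5,7-dihydroxy-2-(4-methoxyphenyl)-4H-chromen-4-one | COc1ccc(cc1)-c1cc(=O)c2c(O)cc(O)cc2o1 | starting material
2 | 7-(benzyloxy)-5-hydroxy-2-(4-methoxyphenyl)-4H-chromen-4-one | COc1ccc(cc1)-c1cc(=O)c2c(O)cc(OCc3ccccc3)cc2o1 | intermediate
3 | 5,7-dimethoxy-2-(4-methoxyphenyl)-4H-chromen-4-one (apigenin trimethyl ether) | COc1ccc(cc1)-c1cc(=O)c2c(OC)cc(OC)cc2o1 | starting material
4 | [5,7-dimethoxy-2-(4-methoxyphenyl)-4-oxo-4H-chromen-8-yl](phenyl)iodonium 4-methylbenzenesulfonate | COc1ccc(cc1)-c1cc(=O)c2c(OC)cc(OC)c([I+]c3ccccc3)c2o1.Cc1ccc(cc1)S(=O)(=O)[O-] | intermediate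
5 | 7-(benzyloxy)-6-[5,7-dimethoxy-2-(4-methoxyphenyl)-4-oxo-4H-chromen-8-yl]-5-hydroxy-2-(4-methoxyphenyl)-4H-chromen-4-one, racemic axis | COc1ccc(cc1)-c1cc(=O)c2c(O)c(-c3c(OC)cc(OC)c4c(=O)cc(-c5ccc(OC)cc5)oc34)c(OCc6ccccc6)cc2o1 | intermediate
6 | 5,7-dihydroxy-6-[5-hydroxy-7-methoxy-2-(4-methoxyphenyl)-4-oxo-4H-chromen-8-yl]-2-(4-methoxyphenyl)-4H-chromen-4-one, racemic axis | COc1ccc(-c2cc(=O)c3c(O)c(-c4c(OC)cc(O)c5c(=O)cc(-c6ccc(OC)cc6)oc45)c(O)cc3o2)cc1 | target

**Count and risks**

Total step count: 3. Longest linear sequence: 3 steps (1 → 2 → 5 → 6).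

Steps most likely to fail:

Step 2. The electron transfer and C–C bond formation may not set in with a weakly nucleophilic CH flanked on both sides, so that the iodonium salt survives or breaks down by ligand coupling with its counter-ion. The first stage may also place the iodane at C6 or C3 of 3. The fallback is a Suzuki–Miyaura coupling of the same two sites; it sets out from 3 and 2 and comes back at 5. From 3, iodination at C8 (I2, AgOCOCF3, CH2Cl2) should give 8-iodo-5,7-dimethoxy-2-(4-methoxyphenyl)-4H-chromen-4-one F1. Miyaura borylation (B2pin2, PdCl2(dppf), KOAc, dioxane, 90 °C) should turn it into 5,7-dimethoxy-2-(4-methoxyphenyl)-8-(4,4,5,5-tetramethyl-1,3,2-dioxaborolan-2-yl)-4H-chromen-4-one F2. From 2, the 6-iodination directed by the free 5-OH (BnMe3NICl2, CaCO3, CH2Cl2–MeOH) should give 7-(benzyloxy)-5-hydroxy-6-iodo-2-(4-methoxyphenyl)-4H-chromen-4-one F3. Coupling of F2 with F3 (Pd(OAc)2, SPhos, K3PO4, toluene–H2O, 100 °C) should give 5.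

Step 3. The unchelated 7''-O-methyl group may be lost beside the intended one, the 5''-O-methyl cleavage may stall, or the benzyl cation may return onto a ring A. The fallback separates the two removals; it sets out from 5 and comes back at 6. Hydrogenolysis (H2, Pd/C, EtOAc–THF, rt) should give 6-[5,7-dimethoxy-2-(4-methoxyphenyl)-4-oxo-4H-chromen-8-yl]-5,7-dihydroxy-2-(4-methoxyphenyl)-4H-chromen-4-one F4 under neutral conditions. AlCl3 in MeCN, which acts only on a methoxy group peri to the carbonyl, should then give 6.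

Step 1. Alkylation may run on to the chelated 5-OH or to carbon. The fallback sets out from 1 and comes back at 2. Exhaustive benzylation (BnBr in excess, K2CO3, DMF, 80 °C) should give 5,7-bis(benzyloxy)-2-(4-methoxyphenyl)-4H-chromen-4-one F5. MgBr2·OEt2 (toluene–Et2O, reflux) should then remove only the benzyl group next to the carbonyl and give 2.

Further compounds
F1 | step 2 | 8-iodo-5,7-dimethoxy-2-(4-methoxyphenyl)-4H-chromen-4-one | COc1ccc(cc1)-c1cc(=O)c2c(OC)cc(OC)c(I)c2o1
F2 | step 2 | 5,7-dimethoxy-2-(4-methoxyphenyl)-8-(4,4,5,5-tetramethyl-1,3,2-dioxaborolan-2-yl)-4H-chromen-4-one | COc1ccc(cc1)-c1cc(=O)c2c(OC)cc(OC)c(B3OC(C)(C)C(C)(C)O3)c2o1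
F3 | step 2 | 7-(benzyloxy)-5-hydroxy-6-iodo-2-(4-methoxyphenyl)-4H-chromen-4-one | COc1ccc(cc1)-c1cc(=O)c2c(O)c(I)c(OCc3ccccc3)cc2o1
F4 | step 3 | 6-[5,7-dimethoxy-2-(4-methoxyphenyl)-4-oxo-4H-chromen-8-yl]-5,7-dihydroxy-2-(4-methoxyphenyl)-4H-chromen-4-one | COc1ccc(cc1)-c1cc(=O)c2c(O)c(-c3c(OC)cc(OC)c4c(=O)cc(-c5ccc(OC)cc5)oc34)c(O)cc2o1
F5 | step 1 | 5,7-bis(benzyloxy)-2-(4-methoxyphenyl)-4H-chromen-4-one | COc1ccc(cc1)-c1cc(=O)c2c(OCc3ccccc3)cc(OCc3ccccc3)cc2o1
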